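Each unit of product, left- or right-handed, costs one reagent and one substrate, so c(reagent) and c(pool), the two substrates together, fall side by side. In the flask c(pool) starts at 82.0 mM and c(reagent) at 102 mM, so the pool is the limiting reagent, and the charge allows the whole pool to react.

| setting | theta | delta | beta | flask |
|---|---|---|---|---|
| left-handed substrate | 57 mM | 90 mM | 41 mM | 41 mM |
| right-handed substrate | 57 mM | 90 mM | 41 mM | 41 mM |
| reagent | 2.5 equiv | 2.5 equiv | 2.5 equiv | 2.50 equiv |
| free catalyst | 5 mol% | 5 mol% | 2.5 mol% | 5 mol% |
| impurity | 1.8 mM | 1.8 mM | 1.8 mM | 1.8 mM |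
| remark | run made earlier | run made earlier | run made earlier |  |
| time |  |  |  | 4.0 h |

| run | time / h | left-handed substrate / % | right-handed substrate / % |
|---|---|---|---|
| theta | 0.200 | 43.6 | 43.4 |
| theta | 0.667 | 36.3 | 36.5 |
| theta | 1.00 | 32.4 | 32.2 |
| theta | 2.00 | 26.6 | 26.9 |
| theta | 2.50 | 24.0 | 23.8 |
| theta | 3.00 | 22.5 | 23.9 |
| delta | 0.250 | 39.2 | 37.9 |
| delta | 0.417 | 32.1 | 33.8 |
| delta | 0.667 | 28.3 | 29.0 |
| delta | 1.33 | 19.3 | 18.4 |
| delta | 2.00 | 12.7 | 14.1 |
| delta | 3.00 | 8.9 | 11.0 |
| beta | 0.250 | 45.8 | 46.6 |
| beta | 0.833 | 46.9 | 46.1 |
| beta | 1.33 | 42.4 | 45.0 |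
| beta | 2.50 | 43.7 | 43.4 |
| beta | 3.00 | 42.7 | 41.5 |

(each reading ± 1 percentage point)

- free catalyst is single-handed; left-handed substrate and right-handed substrate are mirror images of each other, charged as a racemate, each of them at the stated concentration
- the numbers in the tables scatter with a standard deviation of 1 percentage point
- reactions considered so far: reagent + free catalyst + left-handed substrate -> free catalyst + left-handed product; reagent + free catalyst + right-handed substrate -> free catalyst + right-handed product; left-handed substrate <-> right-handed substrate; 2 free catalyst <-> resting dimer; free catalyst + impurity -> spent catalyst A; free catalyst -> spent catalyst B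
- an excess is the difference of the two amounts in percent of their sum
- an excess is below zero if the other one leads

- part of the left-handed substrate and right-handed substrate charged together that has reacted at 4.0 h
- excess of left-handed product over right-handed product in the product at 4.0 h
- excess of right-handed substrate over left-handed substrate among what is left of the two at 4.0 h

Theta's last left-handed and right-handed substrate readings, 22.5 % and 23.9 %, differ by about the scatter, so I treat the pool with one mean rate constant. I call the dose that constant times the time-integral of c(free catalyst). It equals the logarithm of (fraction of reagent left / fraction of pool left), divided by the difference of the two charges.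

At 3.00 h, beta, with 1.03 mM of catalyst, reads 0.00180 mM⁻¹. At 3.00 h, theta, with 2.85 mM, reads 0.00729 mM⁻¹. Between them, the flask's 2.05 mM gives a flask dose of 0.00488 mM⁻¹, which I take for 4.0 h as well.

Turned round, reacting half of the pool needs 0.00889 mM⁻¹, and my flask dose stands below that. Solving for the conversion, I expect 34.5 %.

The forecast gives a higher 39 %, with product excess 40 % and substrate excess 1 %, and says: “The data cannot fix eP”.

    reagent + free catalyst + left-handed substrate → free catalyst + left-handed product (k = 110 L² mol⁻² min⁻¹)
    reagent + free catalyst + right-handed substrate → free catalyst + right-handed product (k = 55.0 L² mol⁻² min⁻¹)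
    left-handed substrate ⇌ right-handed substrate (k = 0.120 min⁻¹)
    2 free catalyst ⇌ resting dimer, settled at all times (K = 1100 L mol⁻¹)
    free catalyst + impurity → spent catalyst A (k = 40.0 L mol⁻¹ min⁻¹)
    free catalyst → spent catalyst B (k = 0.00470 min⁻¹)

The flask gives 36.0 %, product excess 33.0 % and substrate excess 0.0706 %; the forecast's product excess stands 7 percentage points high. The flask's conversion reads back as a dose of 0.00521 mM⁻¹, above my 0.00488 mM⁻¹. The neighbouring flask with 10.0 equiv of reagent holds 3.98 % of the catalyst charged as free catalyst at 4.0 h, the same as the flask, and I carry that dose over. With c(reagent) charged at 410 mM, the dose gives 85.0 %, and that neighbouring flask reacts 84.9 %.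

The data were generated by integration with made-up constants, noise included.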